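Ring B, the cross-conjugated dienone, is a para-quinol methyl ether: its carbonyl carbon C6' lies para to the methoxylated quaternary carbon C3', so ring B is a masked 4-alkylphenol in which C8, the methyl-bearing CH on C3', is benzylic. Everything rests on the C7–C8 disconnection, C7 being the CH2 on dimethoxyphenyl ring A. In the key step an enantioenriched benzylic carbamate of the ring B phenol allyl ether is lithiated at C8 and captures 3,4-dimethoxybenzyl pinacolboronate; stereospecific 1,2-metalate rearrangement forms C7–C8 and protodeboronation leaves C8 configured. Aromatic Claisen rearrangement and methanolic oxidative dearomatisation, steered by C8, complete the target.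

Key step: step 5

Remark: ring B is numbered C1' (allyl-bearing carbon), C2', C3' (quaternary carbon), C4' (enol ether carbon), C5', C6' (carbonyl); the side chain is C7 (CH2), C8 (CH), C9 (CH3). These names are kept for all intermediates.

Step 1
Reactants: 1 1-(4-hydroxy-2-methoxyphenyl)ethan-1-one
Product: 2 1-[2-methoxy-4-(prop-2-en-1-yloxy)phenyl]ethan-1-one
Conditions: allyl bromide (1.2 equiv), K2CO3, acetone, reflux
Reagents that add atoms: allyl bromide, C=CCBr
Why: Williamson ether synthesis (SN2 of the para-acyl phenoxide on allyl bromide); the allyl ether masks the phenol towards s-BuLi and later delivers the allyl group to carbon.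

Step 2
Reactants: 2 1-[2-methoxy-4-(prop-2-en-1-yloxy)phenyl]ethan-1-one
Product: 3 (1S)-1-[2-methoxy-4-(prop-2-en-1-yloxy)phenyl]ethan-1-ol
Conditions: RuCl[(S,S)-TsDPEN](p-cymene) (1 mol %), HCO2H/Et3N (5:2), 40 °C
Reagents that add atoms: none
Why: Noyori asymmetric transfer hydrogenation through an outer-sphere six-membered transition state with the aryl group under the η6-arene, so the (S,S)-catalyst should give the (S)-carbinol as with acetophenone, and the saturated ruthenium hydride should leave the allyl ether alone.

Step 3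
Reactants: 3 (1S)-1-[2-methoxy-4-(prop-2-en-1-yloxy)phenyl]ethan-1-ol
Product: 4 (1S)-1-[2-methoxy-4-(prop-2-en-1-yloxy)phenyl]ethyl N,N-di(propan-2-yl)carbamate
Conditions: NaH, THF, 0 °C; then i-Pr2NCOCl, reflux
Reagents that add atoms: N,N-diisopropylcarbamoyl chloride, CC(C)N(C(C)C)C(Cl)=O
Why: O-carbamoylation of the sodium alkoxide (acyl substitution); the C8–O bond is not broken, so the configuration is kept.

Step 4
Reactants: 5 4-(chloromethyl)-1,2-dimethoxybenzene
Product: 6 2-[(3,4-dimethoxyphenyl)methyl]-4,4,5,5-tetramethyl-1,3,2-dioxaborolane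
Conditions: B2pin2 (1.1 equiv), Pd(dba)2 (3 mol %), P(4-MeOC6H4)3 (6 mol %), KOAc, toluene, 50 °C
Reagents that add atoms: bis(pinacolato)diboron, CC1(C)OB(OC1(C)C)B1OC(C)(C)C(C)(C)O1
Why: Miyaura borylation of a benzylic chloride: oxidative addition to zerovalent palladium, acetate-assisted transmetalation with the diboron, and reductive elimination of the benzyl–boron bond.

Step 5
Reactants: 4 (1S)-1-[2-methoxy-4-(prop-2-en-1-yloxy)phenyl]ethyl N,N-di(propan-2-yl)carbamate, 6 2-[(3,4-dimethoxyphenyl)methyl]-4,4,5,5-tetramethyl-1,3,2-dioxaborolane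
Product: 10 1-[(2S)-1-(3,4-dimethoxyphenyl)propan-2-yl]-2-methoxy-4-(prop-2-en-1-yloxy)benzene, via α-lithiated carbamate 7 (not isolated), via lithium boronate complex 8 (not isolated), via tertiary boronic ester 9 (not isolated)
Conditions: s-BuLi (1.2 equiv), Et2O, −78 °C, 30 min; 6 (1.3 equiv), −78 °C, 1 h, then 35 °C, 12 h; solvent change to toluene, Bu4NF·3H2O (3 equiv), 60 °C
Reagents that add atoms: none
Why: s-BuLi, pre-complexed to the carbamate carbonyl, removes the benzylic C8 proton with retention to give the configurationally stable organolithium 7, which boronic ester 6 captures with retention to form boronate complex 8; on warming, the 3,4-dimethoxybenzyl group migrates from boron to C8 anti-periplanar to the departing carbamate (inversion at C8), forming the C7–C8 bond in tertiary boronic ester 9. Fluoride then converts 9 into a fluoroboronate whose C–B bond is protonated by water with retention, so the net result is that the benzyl group stands where the C8–H of 4 stood and the new hydrogen where the carbamate oxygen stood, which is (S) in 10. The closest known reaction type is the lithiation–borylation–protodeboronation of enantioenriched secondary benzylic carbamates, a stereospecific 1,2-metalate rearrangement. No ring is closed. The C8 stereocentre is controlled solely by the carbinol configuration of 4 through this fixed sequence of retention, retention, inversion and retention. The step needs benzylic deprotonation to outrun metalation next to the allyl ether oxygen or at C5' between the two ring oxygens, which the complex-induced proximity of the carbamate, diamine-free Et2O and −78 °C should secure, and it needs carbon rather than oxygen to migrate, which the high migratory aptitude of benzyl on a pinacol boronate secures.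

Step 6
Reactants: 10 1-[(2S)-1-(3,4-dimethoxyphenyl)propan-2-yl]-2-methoxy-4-(prop-2-en-1-yloxy)benzene
Product: 11 4-[(2S)-1-(3,4-dimethoxyphenyl)propan-2-yl]-5-methoxy-2-(prop-2-en-1-yl)phenol
Conditions: N,N-diethylaniline, 190 °C, sealed tube
Reagents that add atoms: none
Why: Aromatic Claisen rearrangement ([3,3] shift, then tautomerisation to the phenol); C5' lies between the ether oxygen and the C4' methoxy group, whose methyl is pushed towards C5' by the bulky C3' substituent, so the allyl group should go to C1', and C8 is not involved.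

Step 7
Reactants: 11 4-[(2S)-1-(3,4-dimethoxyphenyl)propan-2-yl]-5-methoxy-2-(prop-2-en-1-yl)phenol
Product: 12 (4S)-4-[(2S)-1-(3,4-dimethoxyphenyl)propan-2-yl]-4,5-dimethoxy-2-(prop-2-en-1-yl)cyclohexa-2,5-dien-1-one (CNP0204170.3)
Conditions: PhI(OAc)2 (1.1 equiv), MeOH, −20 to 0 °C
Reagents that add atoms: methanol, CO
Why: Oxidative dearomatisation of a para-alkylphenol to a para-quinol methyl ether (ligand exchange to an aryloxy-λ3-iodane, then methanol adds to the para carbon C3' as iodobenzene leaves); with the C8–H bond eclipsing the ring on the side of the C4' methoxy group (allylic 1,3-strain), methanol should enter on the face carrying the C9 methyl, anti to the larger arylmethyl group, which gives (S) at C3'.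

Compound list
1 | 1-(4-hydroxy-2-methoxyphenyl)ethan-1-one | CC(=O)c1ccc(O)cc1OC | starting material
2 | 1-[2-methoxy-4-(prop-2-en-1-yloxy)phenyl]ethan-1-one | CC(=O)c1ccc(OCC=C)cc1OC | intermediate
3 | (1S)-1-[2-methoxy-4-(prop-2-en-1-yloxy)phenyl]ethan-1-ol | C[C@H](O)c1ccc(OCC=C)cc1OC | intermediate
4 | (1S)-1-[2-methoxy-4-(prop-2-en-1-yloxy)phenyl]ethyl N,N-di(propan-2-yl)carbamate | C[C@H](OC(=O)N(C(C)C)C(C)C)c1ccc(OCC=C)cc1OC | intermediate
5 | 4-(chloromethyl)-1,2-dimethoxybenzene | COc1ccc(CCl)cc1OC | starting material
6 | 2-[(3,4-dimethoxyphenyl)methyl]-4,4,5,5-tetramethyl-1,3,2-dioxaborolane | COc1ccc(CB2OC(C)(C)C(C)(C)O2)cc1OC | intermediate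
7 | (1S)-1-lithio-1-[2-methoxy-4-(prop-2-en-1-yloxy)phenyl]ethyl N,N-di(propan-2-yl)carbamate | C[C@]([Li])(OC(=O)N(C(C)C)C(C)C)c1ccc(OCC=C)cc1OC | intermediate (not isolated)
8 | lithium [(1S)-1-(diisopropylcarbamoyloxy)-1-[2-methoxy-4-(prop-2-en-1-yloxy)phenyl]ethyl][(3,4-dimethoxyphenyl)methyl](pinacolato)borate | [Li+].C[C@]([B-]1(Cc2ccc(OC)c(OC)c2)OC(C)(C)C(C)(C)O1)(OC(=O)N(C(C)C)C(C)C)c1ccc(OCC=C)cc1OC | intermediate (not isolated)
9 | 2-[(2S)-1-(3,4-dimethoxyphenyl)-2-[2-methoxy-4-(prop-2-en-1-yloxy)phenyl]propan-2-yl]-4,4,5,5-tetramethyl-1,3,2-dioxaborolane | C[C@@](B1OC(C)(C)C(C)(C)O1)(Cc1ccc(OC)c(OC)c1)c1ccc(OCC=C)cc1OC | intermediate (not isolated)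
10 | 1-[(2S)-1-(3,4-dimethoxyphenyl)propan-2-yl]-2-methoxy-4-(prop-2-en-1-yloxy)benzene | C[C@@H](Cc1ccc(OC)c(OC)c1)c1ccc(OCC=C)cc1OC | intermediate
11 | 4-[(2S)-1-(3,4-dimethoxyphenyl)propan-2-yl]-5-methoxy-2-(prop-2-en-1-yl)phenol | C=CCc1cc([C@@H](C)Cc2ccc(OC)c(OC)c2)c(OC)cc1O | intermediate
12 | (4S)-4-[(2S)-1-(3,4-dimethoxyphenyl)propan-2-yl]-4,5-dimethoxy-2-(prop-2-en-1-yl)cyclohexa-2,5-dien-1-one | C=CCC1=C[C@@](OC)([C@@H](C)Cc2ccc(OC)c(OC)c2)C(OC)=CC1=O | target

Total step count: 7. Longest linear sequence: 6 steps (steps 1, 2, 3, 5, 6, 7).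

Steps most likely to fail

Step 7. The stereochemical argument rests on acyclic 1,2-induction, so methanol may discriminate poorly between the two faces of C3'; the oxidised ring could also be captured by electron-rich ring A instead of by methanol. Fallback: setting out from 11, oxidation with PhI(OCOCF3)2 in MeCN/H2O at 0 °C would give the two tertiary para-quinols, (4S)-4-[(2S)-1-(3,4-dimethoxyphenyl)propan-2-yl]-4-hydroxy-5-methoxy-2-(prop-2-en-1-yl)cyclohexa-2,5-dien-1-one F1 and (4R)-4-[(2S)-1-(3,4-dimethoxyphenyl)propan-2-yl]-4-hydroxy-5-methoxy-2-(prop-2-en-1-yl)cyclohexa-2,5-dien-1-one F2. Their free hydroxyl groups should allow separation on silica. F1 is O-methylated (MeI, Ag2O, CH2Cl2) and so comes back to the route at 12; F2 is reduced with Zn in AcOH back to 11 for another pass.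

Step 5. s-BuLi may deprotonate next to the allyl ether oxygen in competition with the carbamate-directed lithiation, boronate formation may reverse with erosion of configuration, or protonolysis of the C–B bond may be sluggish on the electron-rich ring. Fallback: an enantioconvergent nickel-catalysed Negishi coupling that needs neither organolithium nor boron. Setting out from 3, HCl (4 M in dioxane) in CH2Cl2 at −20 °C gives the racemic chloride 1-(1-chloroethyl)-2-methoxy-4-(prop-2-en-1-yloxy)benzene F3, used at once. From 5, zinc dust and LiCl in THF give [(3,4-dimethoxyphenyl)methyl]zinc chloride F4. Coupling of F3 with F4 (NiBr2·diglyme 10 mol %, the i-Pr-Pybox enantiomer that leads to the (S)-product, DMA, 0 °C) passes through a benzylic radical common to both enantiomers of F3 and comes back to the route at 10.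

Step 6. The allyl group may migrate in part to the other ortho carbon C5', or the hot phenol may undergo side reactions of the allyl group. Fallback: the allyl group is placed by electrophilic substitution instead of a sigmatropic shift. Setting out from 10, Pd(PPh3)4 and morpholine in THF remove the O-allyl group to give 4-[(2S)-1-(3,4-dimethoxyphenyl)propan-2-yl]-3-methoxyphenol F5. NBS in MeCN at −20 °C should brominate ortho to the hydroxyl and para to the methoxy group to give 2-bromo-4-[(2S)-1-(3,4-dimethoxyphenyl)propan-2-yl]-5-methoxyphenol F6. Stille coupling of F6 with allyltributylstannane (Pd(PPh3)4, DMF, 90 °C) comes back to the route at 11.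

Further compounds
F1 | step 7 | (4S)-4-[(2S)-1-(3,4-dimethoxyphenyl)propan-2-yl]-4-hydroxy-5-methoxy-2-(prop-2-en-1-yl)cyclohexa-2,5-dien-1-one | C=CCC1=C[C@@](O)([C@@H](C)Cc2ccc(OC)c(OC)c2)C(OC)=CC1=O
F2 | step 7 | (4R)-4-[(2S)-1-(3,4-dimethoxyphenyl)propan-2-yl]-4-hydroxy-5-methoxy-2-(prop-2-en-1-yl)cyclohexa-2,5-dien-1-one | C=CCC1=C[C@](O)([C@@H](C)Cc2ccc(OC)c(OC)c2)C(OC)=CC1=O
F3 | step 5 | 1-(1-chloroethyl)-2-methoxy-4-(prop-2-en-1-yloxy)benzene (racemic) | CC(Cl)c1ccc(OCC=C)cc1OC
F4 | step 5 | [(3,4-dimethoxyphenyl)methyl]zinc chloride | COc1ccc(C[Zn]Cl)cc1OC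
F5 | step 6 | 4-[(2S)-1-(3,4-dimethoxyphenyl)propan-2-yl]-3-methoxyphenol | C[C@@H](Cc1ccc(OC)c(OC)c1)c1ccc(O)cc1OC
F6 | step 6 | 2-bromo-4-[(2S)-1-(3,4-dimethoxyphenyl)propan-2-yl]-5-methoxyphenol | Brc1cc([C@@H](C)Cc2ccc(OC)c(OC)c2)c(OC)cc1O
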